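Charge more Rx and you expect more Gy, and that expectation is the trap in this row of flasks. Dz, charged at 0.50 µM, gives the working form Uv, Uv turns Rx into Gy, and Rx also takes Gy away to Zu.

| flask | Rx | Dz | remark | time |
|---|---|---|---|---|
| dusk | 4.500 × 10⁻⁵ M | 0.50 µM | run made earlier |  |
| winter | 0.0037 M | 0.50 µM | run made earlier |  |
| Wednesday's | 6.0 × 10⁻⁵ M | 0.50 µM |  | 2.5 min |
| Sunday's | 1.5 × 10⁻⁴ M | 0.50 µM |  | 2.5 min |
| Friday's | 5.0 × 10⁻⁴ M | 0.50 µM |  | 2.5 min |
| Tuesday's | 0.0015 M | 0.50 µM |  | 2.5 min |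
| Monday's | 0.0050 M | 0.50 µM |  | 2.5 min |

- dusk (time / s: Gy / %, Rx / %): 10.0: 60.1, 39.7; 15.0: 69.5, 28.2; 20.0: 75.1, 22.9; 30.0: 79.7, 16.8; 50.0: 84.2, 11.2; 80.0: 86.0, 8.4
- winter (time / s: Gy / %, Rx / %): 10.0: 1.4, 94.0; 12.0: 0.9, 93.7; 20.0: 1.6, 90.3; 30.0: 0.5, 86.7; 50.0: 0, 84.5; 60.0: 0, 84.0; 80.0: 0, 82.9

(readings scatter by 0.5 percentage points)

- percent here means Rx units held: one Zu counts as two
- steps under discussion: 2 Uv -> Ez; Rx + Uv -> Gy + Uv; Dz <-> Uv; Rx + Gy -> Zu
- "hardly changes" means that all values lie within two and a half points (for a concentration: within two and a half percent of the largest)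
- a step back or a flat step of under half a percent of the largest counts as no turn

1. [Gy] at the end for Wednesday's, Sunday's, Friday's, Tuesday's, Monday's, in this order
2. the shape of the row from first to last (rises, then falls / falls, then rises / falls all the way / rises all the way / hardly changes)

Two readings seem not to go together: by 80.0 s the winter run has lost 17.1% of its Rx, which is more Rx than the dusk run held at the start, yet its Gy reads 0% of the charge, while the dusk run at that time reads 86.0%.

The dusk run clears this up. Between 30.0 s and 80.0 s its fractions of Rx and Gy together fall by 2.1 percentage points, and each turn to Zu removes one Rx and one Gy. Dividing that fall by twice the time, the charge and the mean fractions gives my reading of the eating constant, 44.7 M⁻¹ s⁻¹, a reading that carries the scatter of those points.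

One over this constant times the Rx charged is the survival time of Gy, its pseudo-first-order lifetime, and it grows as Rx falls. In the dusk run it is 497 s, longer than the run's 80.0 s. In the winter run it is 6.05 s, shorter than that time, so winter's Gy is eaten and its lost Rx stands in Zu.

Against the 2.5 min of the new flasks, survival is 373 s in Wednesday's, longer than the run, and 4.47 s in Monday's, far shorter. So I expect the row to rise while survival outlasts the run and to fall once survival is far shorter than the run.

The forecast, built on a constant of about 60 where I read 44.7 M⁻¹ s⁻¹, gives 5.000 × 10⁻⁵ M, 8.500 × 10⁻⁵ M, 1.000 × 10⁻⁴ M, 1.500 × 10⁻⁵ M and 2.700 × 10⁻⁶ M, a row that rises, then falls, with the words “Mid Rx loses Gy to Zu”.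

    2 Uv → Ez (k = 7.50 × 10⁵ M⁻¹ s⁻¹)
    Rx + Uv → Gy + Uv, rate k2*[Rx]*[Uv]/(1 + ([Rx]/Km2) + ([Gy]/Kp2)) (0.120 mM, 0.210 mM, k = 8.30 × 10⁵ M⁻¹ s⁻¹)
    Dz ⇌ Uv (K = 14.0, k = 0.250 s⁻¹)
    Rx + Gy → Zu (k = 50.0 M⁻¹ s⁻¹)

The flasks give 5.09 × 10⁻⁵ M, 9.69 × 10⁻⁵ M, 9.22 × 10⁻⁵ M, 1.36 × 10⁻⁵ M and 2.42 × 10⁻⁶ M, a row that rises, then falls. The row turns at a charge of 2.8 × 10⁻⁴ M. At that charge the survival time of Gy, from the eating constant read in the dusk run, is 80.1 s, about half of the 2.5 min run.

All runs come from a simulation with constants of no real substance; noise was put on by code.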